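**Plan**
- Atom labels used below: C1 (ring-fusion C–CH3), C2, C3, C4 (C(OH)i-Pr), C5 (ring-fusion CH), C6 (CH–O-aroyl), C7 (CH2), C8 (C–CH3), C9 (=CH), C10 (C=O).
- Cuts, in retrosynthetic order: the ester C–O bond; C6–O and C7–H (back to a C6=C7 alkene through its epoxide); C1–CH3 (back to a C1=C10 silyl enol ether through a cyclopropane); C4–i-Pr (back to a C4 ketone); then C5–C1 and C5–C6 together, which gives back an aryl diazo ketone.
- Enabling feature: C1 and C6–C10 of the seven-membered ring are the six carbons of a 2-silyloxy-4-methylphenyl ring (C8 methyl and C10 oxygen already in place), C5 is one carbene carbon, and C2–C3–C4(=O) is the tether that makes the cyclopentanone.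
- Forward: the arene receives its tether and diazo carbon (steps 1–4); step 5 closes the five-membered ring and expands the benzene ring to the seven-membered ring in one operation; steps 6–11 add i-Pr, CH3, the C6 oxygen and the ester.
- Stereochemistry: C5 from the chiral copper catalyst; C4 by addition anti to C6; C1 by CH2 delivery from the C4 hydroxyl; C6 by epoxidation anti to the C1 methyl group.

Key step: step 5

Remark: the sense of induction of the copper bis(oxazoline) catalyst with this ortho-silyloxy arene is taken as assignable in a first run, and the ligand antipode that leads to (8aR)-10 is the one used.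

**Route**

Step 1
Reactants: 1 2-hydroxy-4-methylbenzaldehyde
Product: 2 4-methyl-2-{[tri(propan-2-yl)silyl]oxy}benzaldehyde
Conditions: i-Pr3SiCl (1.2 equiv), imidazole (2.5 equiv), DMF, rt
Reagents that add atoms: triisopropylsilyl chloride, CC(C)[Si](Cl)(C(C)C)C(C)C
Why: Imidazole-promoted silylation of the phenol (silyl ether formation) installs a bulky aryl silyl ether that will later be the C10 silyl enol ether and will block the neighbouring ortho position in step 5, and no stereocentre is formed.

Step 2
Reactants: 2 4-methyl-2-{[tri(propan-2-yl)silyl]oxy}benzaldehyde; 3 benzyl (triphenylphosphoranylidene)acetate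
Product: 4 benzyl (2E)-3-(4-methyl-2-{[tri(propan-2-yl)silyl]oxy}phenyl)prop-2-enoate
Conditions: toluene, 80 °C
Reagents that add atoms: none
Why: Wittig olefination with a stabilised ylide should give the E cinnamate under neutral conditions that leave the aryl silyl ether untouched, the aldehyde carbon becoming C2 and the ylide carbons C3 and C4.

Step 3
Reactants: 4 benzyl (2E)-3-(4-methyl-2-{[tri(propan-2-yl)silyl]oxy}phenyl)prop-2-enoate
Product: 5 3-(4-methyl-2-{[tri(propan-2-yl)silyl]oxy}phenyl)propanoic acid
Conditions: H2 (1 atm), 10% Pd/C, EtOAc, rt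
Reagents that add atoms: none
Why: Catalytic hydrogenation saturates the conjugated alkene and hydrogenolyses the benzyl ester in the same operation, while the arene and the aryl silyl ether are inert under these conditions.

Step 4
Reactants: 5 3-(4-methyl-2-{[tri(propan-2-yl)silyl]oxy}phenyl)propanoic acid; 6 (trimethylsilyl)diazomethane
Product: 8 1-diazo-4-(4-methyl-2-{[tri(propan-2-yl)silyl]oxy}phenyl)butan-2-one, via acid chloride 7 (not isolated)
Conditions: (COCl)2 (1.3 equiv), DMF (catalytic), CH2Cl2, 0 °C → rt, then evaporation; 6 (2.2 equiv), THF–MeCN (1:1), 0 °C → rt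
Reagents that add atoms: none
Why: The acid chloride acylates (trimethylsilyl)diazomethane at carbon and chloride removes the silyl group (Arndt–Eistert-type synthesis of an α-diazo ketone), which introduces C5 as the diazo carbon.

Step 5
Reactants: 8 1-diazo-4-(4-methyl-2-{[tri(propan-2-yl)silyl]oxy}phenyl)butan-2-one
Product: 10 (8aR)-6-methyl-4-{[tri(propan-2-yl)silyl]oxy}-3,8a-dihydroazulen-1(2H)-one, via norcaradiene 9 (not isolated)
Conditions: CuCl (5 mol %), NaB[3,5-(CF3)2C6H3]4 (6 mol %), C2-symmetric 2,2'-(propane-2,2-diyl)bis(4-tert-butyl-4,5-dihydrooxazole) (6 mol %, one antipode, see remark), CH2Cl2, reflux, slow addition of 8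
Reagents that add atoms: none
Why: The monovalent copper catalyst converts the diazo ketone, with loss of N2, into an electrophilic copper carbene that cyclopropanates the ipso–ortho π bond of the arene (C1–C6) to give norcaradiene 9, and thermal disrotatory 6π electrocyclic opening then cleaves the C1–C6 bond to give the cycloheptatriene. This is the intramolecular Buchner reaction of 1-diazo-4-arylbutan-2-ones, a known route to 3,8a-dihydroazulen-1(2H)-ones that is enantioselective with copper bis(oxazoline) catalysts. The five-membered ring closes when the tethered carbene carbon C5 bonds to the ipso carbon C1 (exo attack through the C2–C3–C4 tether), whereas the seven-membered ring is not made by cyclisation but by ring expansion of the benzene ring as C5 is inserted between C1 and C6. The only new stereocentre, C5, is set by the bis(oxazoline) ligand, which differentiates the enantiotopic faces of carbene approach to the arene. The required regioselectivity (C1–C6 and not C1–C10) should be secured by the bulky triisopropylsilyloxy group on C10, which blocks the other ipso–ortho bond, and the non-acidic medium should prevent the known acid-induced isomerisation of such azulenones to 2-tetralones.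

Step 6
Reactants: 10 (8aR)-6-methyl-4-{[tri(propan-2-yl)silyl]oxy}-3,8a-dihydroazulen-1(2H)-one
Product: 11 (1R,8aR)-6-methyl-1-(propan-2-yl)-4-{[tri(propan-2-yl)silyl]oxy}-1,2,3,8a-tetrahydroazulen-1-ol
Conditions: CeCl3 (anhydrous, 1.5 equiv), i-PrMgCl (1.5 equiv), THF, −78 °C; then 10; aq NH4Cl
Reagents that add atoms: isopropylmagnesium chloride, CC(C)[Mg]Cl
Why: The weakly basic organocerium reagent undergoes 1,2-addition to the ketone (organocerium carbonyl addition) without removing the acidic C5–H, and it should attack the cyclopentanone face that carries H5 because the vinylic C6–H projects under the opposite face, so that the isopropyl group is cis to H5 and the C4 hydroxyl is cis to C6.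

Step 7
Reactants: 11 (1R,8aR)-6-methyl-1-(propan-2-yl)-4-{[tri(propan-2-yl)silyl]oxy}-1,2,3,8a-tetrahydroazulen-1-ol
Product: 12 5-methyl-9-(propan-2-yl)-3-{[tri(propan-2-yl)silyl]oxy}tricyclo[6.3.0.0(1,3)]undeca-4,6-dien-9-ol (11 with a CH2 group bridging C1 and C10 on the face of the C4 hydroxyl, anti to H5)
Conditions: Et2Zn (2.0 equiv), CH2I2 (2.0 equiv), CH2Cl2, −20 → 0 °C; aq NH4Cl
Reagents that add atoms: diiodomethane, ICI
Why: In this hydroxyl-directed Simmons–Smith cyclopropanation the zinc alkoxide at C4 should deliver the methylene to the most electron-rich double bond, the C1=C10 silyl enol ether, on the face of the hydroxyl, so that the new C1–CH2 bond is cis to O4 and trans to H5 and C10 follows by syn addition.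

Step 8
Reactants: 12 5-methyl-9-(propan-2-yl)-3-{[tri(propan-2-yl)silyl]oxy}tricyclo[6.3.0.0(1,3)]undeca-4,6-dien-9-ol
Product: 14 (3R,3aR,8aS)-3-hydroxy-6,8a-dimethyl-3-(propan-2-yl)-1,2,3,3a-tetrahydroazulen-8(8aH)-one, via cyclopropanol 13 (not isolated)
Conditions: Bu4NF (1.2 equiv), THF–MeOH (10:1), 0 °C → rt; aq NH4Cl
Reagents that add atoms: none
Why: Fluoride desilylation releases the 1-alkenylcyclopropanolate, which should undergo the known base-induced cyclopropanol ring opening at the bond to the least substituted carbon (C10–CH2) with protonation by methanol, so that the CH2 becomes the C1 methyl group with retention at C1 and C10 becomes the dienone carbonyl (α-methylation of a ketone through its siloxycyclopropane).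

Step 9
Reactants: 14 (3R,3aR,8aS)-3-hydroxy-6,8a-dimethyl-3-(propan-2-yl)-1,2,3,3a-tetrahydroazulen-8(8aH)-one
Product: 15 (3R,3aS,4R,5S,8aS)-4,5-epoxy-3-hydroxy-6,8a-dimethyl-3-(propan-2-yl)-1,2,3,3a,4,5-hexahydroazulen-8(8aH)-one (epoxide on C6–C7, oxygen syn to H5)
Conditions: dimethyldioxirane (1.1 equiv, about 0.07 M in acetone), 0 °C
Reagents that add atoms: dimethyldioxirane, CC1(C)OO1
Why: Electrophilic epoxidation of a 2,4-dienone takes place at the distal, more electron-rich γ,δ-double bond (C6=C7), and the pseudo-axial C1 methyl group together with the C4 carbinol carbon should shield the face anti to H5, so that oxygen is delivered syn to H5 and C6 receives the configuration of the target while C7 is an auxiliary centre erased in step 10.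

Step 10
Reactants: 15 (3R,3aS,4R,5S,8aS)-4,5-epoxy-3-hydroxy-6,8a-dimethyl-3-(propan-2-yl)-1,2,3,3a,4,5-hexahydroazulen-8(8aH)-one
Product: 16 (3R,3aS,4S,8aS)-3,4-dihydroxy-6,8a-dimethyl-3-(propan-2-yl)-1,2,3,3a,4,5-hexahydroazulen-8(8aH)-one
Conditions: Pd2(dba)3·CHCl3 (2.5 mol %), n-Bu3P (10 mol %), HCO2H (5 equiv), Et3N (2 equiv), 1,4-dioxane, rt
Reagents that add atoms: none
Why: In this palladium-catalysed formate hydrogenolysis of an alkenyl oxirane (π-allyl chemistry of the Tsuji–Trost type) zerovalent palladium ionises the allylic C7–O bond to a π-allyl complex over C7–C9 and hydride from formate is transferred to C7, so that the C6–O bond and its configuration are untouched and the C8=C9 double bond stays conjugated with the C10 ketone.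

Step 11
Reactants: 16 (3R,3aS,4S,8aS)-3,4-dihydroxy-6,8a-dimethyl-3-(propan-2-yl)-1,2,3,3a,4,5-hexahydroazulen-8(8aH)-one; 17 3,4,5-trimethoxybenzoyl chloride
Product: 18 (3R,3aS,4S,8aS)-3-hydroxy-6,8a-dimethyl-8-oxo-3-(propan-2-yl)-1,2,3,3a,4,5,8,8a-octahydroazulen-4-yl 3,4,5-trimethoxybenzoate (CNP0218356.1)
Conditions: 17 (1.3 equiv), pyridine (3 equiv), DMAP (0.2 equiv), CH2Cl2, 0 °C → rt
Reagents that add atoms: none
Why: DMAP-catalysed acylation with the acid chloride (esterification) should take place at the secondary C6 hydroxyl with retention, the hindered tertiary C4 hydroxyl being unreactive, and the weak base and low temperature should avoid vinylogous β-elimination of the δ-acyloxy enone.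

**Compound list**

1 | 2-hydroxy-4-methylbenzaldehyde | Cc1ccc(C=O)c(O)c1 | starting material
2 | 4-methyl-2-{[tri(propan-2-yl)silyl]oxy}benzaldehyde | Cc1ccc(C=O)c(O[Si](C(C)C)(C(C)C)C(C)C)c1 | intermediate
3 | benzyl (triphenylphosphoranylidene)acetate | O=C(C=P(c1ccccc1)(c1ccccc1)c1ccccc1)OCc1ccccc1 | starting material
4 | benzyl (2E)-3-(4-methyl-2-{[tri(propan-2-yl)silyl]oxy}phenyl)prop-2-enoate | Cc1ccc(/C=C/C(=O)OCc2ccccc2)c(O[Si](C(C)C)(C(C)C)C(C)C)c1 | intermediate
5 | 3-(4-methyl-2-{[tri(propan-2-yl)silyl]oxy}phenyl)propanoic acid | Cc1ccc(CCC(=O)O)c(O[Si](C(C)C)(C(C)C)C(C)C)c1 | intermediate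
6 | (trimethylsilyl)diazomethane | C[Si](C)(C)C=[N+]=[N-] | starting material
7 | 3-(4-methyl-2-{[tri(propan-2-yl)silyl]oxy}phenyl)propanoyl chloride | Cc1ccc(CCC(=O)Cl)c(O[Si](C(C)C)(C(C)C)C(C)C)c1 | intermediate (not isolated)
8 | 1-diazo-4-(4-methyl-2-{[tri(propan-2-yl)silyl]oxy}phenyl)butan-2-one | Cc1ccc(CCC(=O)C=[N+]=[N-])c(O[Si](C(C)C)(C(C)C)C(C)C)c1 | intermediate
9 | norcaradiene tautomer of 10: 8-methyl-10-{[tri(propan-2-yl)silyl]oxy}tricyclo[4.4.0.0(1,5)]deca-7,9-dien-4-one, cyclopropane C1–C5–C6 cis-fused to both rings | O=C1CC[C@@]23C(O[Si](C(C)C)(C(C)C)C(C)C)=CC(C)=C[C@@H]2[C@@H]13 | intermediate (not isolated)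
10 | (8aR)-6-methyl-4-{[tri(propan-2-yl)silyl]oxy}-3,8a-dihydroazulen-1(2H)-one | O=C1CCC2=C(O[Si](C(C)C)(C(C)C)C(C)C)C=C(C)C=C[C@@H]12 | intermediate
11 | (1R,8aR)-6-methyl-1-(propan-2-yl)-4-{[tri(propan-2-yl)silyl]oxy}-1,2,3,8a-tetrahydroazulen-1-ol | CC(C)[C@]1(O)CCC2=C(O[Si](C(C)C)(C(C)C)C(C)C)C=C(C)C=C[C@@H]12 | intermediate
12 | 5-methyl-9-(propan-2-yl)-3-{[tri(propan-2-yl)silyl]oxy}tricyclo[6.3.0.0(1,3)]undeca-4,6-dien-9-ol, CH2 bridging C1 and C10 cis to the C4 hydroxyl and trans to H5 | CC(C)[C@]1(O)CC[C@]23C[C@@]2(O[Si](C(C)C)(C(C)C)C(C)C)C=C(C)C=C[C@@H]13 | intermediate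
13 | 5-methyl-9-(propan-2-yl)tricyclo[6.3.0.0(1,3)]undeca-4,6-diene-3,9-diol (cyclopropanol, present as its alkoxide), same configuration as 12 | CC(C)[C@]1(O)CC[C@]23C[C@@]2(O)C=C(C)C=C[C@@H]13 | intermediate (not isolated)
14 | (3R,3aR,8aS)-3-hydroxy-6,8a-dimethyl-3-(propan-2-yl)-1,2,3,3a-tetrahydroazulen-8(8aH)-one | CC(C)[C@]1(O)CC[C@]2(C)C(=O)C=C(C)C=C[C@@H]12 | intermediate
15 | (3R,3aS,4R,5S,8aS)-4,5-epoxy-3-hydroxy-6,8a-dimethyl-3-(propan-2-yl)-1,2,3,3a,4,5-hexahydroazulen-8(8aH)-one | CC(C)[C@]1(O)CC[C@]2(C)C(=O)C=C(C)[C@@H]3O[C@@H]3[C@@H]12 | intermediate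
16 | (3R,3aS,4S,8aS)-3,4-dihydroxy-6,8a-dimethyl-3-(propan-2-yl)-1,2,3,3a,4,5-hexahydroazulen-8(8aH)-one | CC(C)[C@]1(O)CC[C@]2(C)C(=O)C=C(C)C[C@H](O)[C@@H]12 | intermediate
17 | 3,4,5-trimethoxybenzoyl chloride | COc1cc(C(=O)Cl)cc(OC)c1OC | starting material
18 | (3R,3aS,4S,8aS)-3-hydroxy-6,8a-dimethyl-8-oxo-3-(propan-2-yl)-1,2,3,3a,4,5,8,8a-octahydroazulen-4-yl 3,4,5-trimethoxybenzoate | COc1cc(C(=O)O[C@H]2CC(C)=CC(=O)[C@@]3(C)CC[C@@](O)(C(C)C)[C@H]23)cc(OC)c1OC | target

**Count and risks**

Total steps: 11. Longest linear sequence: 11 steps (1 → 18); compounds 3, 6 and 17 are bought.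

Steps most likely to fail, in order of risk:

1. Step 7. The C4 alkoxide is also within reach of the C6=C7 bond, so the carbenoid may be delivered to the diene part or add twice, or the hindered tetrasubstituted enol ether may react too slowly.

2. Step 9. Hydrogen-bond delivery of the oxidant by the C4 hydroxyl may override the steric bias and lead to epoxidation on the face anti to H5, hence to the wrong configuration at C6. The fallback is a stereoconvergent oxidation followed by hydroxyl-directed reduction. It sets out from 14: the epoxidation product, including the epimeric epoxide F1, is opened under the conditions of step 10 to give the C6 epimer of 16 F2 beside any 16. Dess–Martin periodinane (NaHCO3, CH2Cl2, rt) oxidises both secondary alcohols to the one C6 ketone F3. Me4NBH(OAc)3 in MeCN–AcOH at −20 °C, bound to the C4 hydroxyl, should then deliver hydride to C6 on the hydroxyl face (Evans–Saksena anti reduction of a β-hydroxy ketone, the C10 enone lacking a directing group), which gives 16.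

3. Step 5. Enantiofacial discrimination may be insufficient with the ortho-silyloxy substituent, or the cationic copper salt may isomerise the product. The fallback is a racemic ring expansion followed by resolution. It sets out from 8: Rh2(OAc)4 (0.5 mol %) in CH2Cl2 at rt gives the racemic azulenone F4, and organocerium addition as in step 6 gives the racemic tertiary alcohol F5. Preparative HPLC on a chiral stationary phase (amylose tris(3,5-dimethylphenylcarbamate)) separates the enantiomers, and the (1R,8aR) enantiomer is 11.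

Further compounds
F1 | step 9 | C6/C7-epimeric epoxide of 15 (epoxide oxygen anti to H5) | CC(C)[C@]1(O)CC[C@]2(C)C(=O)C=C(C)[C@H]3O[C@H]3[C@@H]12
F2 | step 9 | C6 epimer of 16 (C6 hydroxyl anti to H5) | CC(C)[C@]1(O)CC[C@]2(C)C(=O)C=C(C)C[C@@H](O)[C@@H]12
F3 | step 9 | C6 ketone: 3-hydroxy-6,8a-dimethyl-3-(propan-2-yl)-2,3,3a,5-tetrahydroazulene-4,8(1H,8aH)-dione, configuration at C1, C4 and C5 as in 16 | CC(C)[C@]1(O)CC[C@]2(C)C(=O)C=C(C)CC(=O)[C@@H]12
F4 | step 5 | racemic 10 | O=C1CCC2=C(O[Si](C(C)C)(C(C)C)C(C)C)C=C(C)C=C[C@@H]12.O=C1CCC2=C(O[Si](C(C)C)(C(C)C)C(C)C)C=C(C)C=C[C@H]12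
F5 | step 5 | racemic 11, relative configuration (1R*,8aR*) | CC(C)[C@]1(O)CCC2=C(O[Si](C(C)C)(C(C)C)C(C)C)C=C(C)C=C[C@@H]12.CC(C)[C@@]1(O)CCC2=C(O[Si](C(C)C)(C(C)C)C(C)C)C=C(C)C=C[C@H]12
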